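24.8% of the charge reads as neither solid nor product in Friday's flask at 60.0 min, so I treat each flask as a tank with a steady feed and a residence time.

| flask | solid substrate | reagent | temperature | remark | time |
|---|---|---|---|---|---|
| Friday's | 0.30 M | 0.45 M | 32 °C | run made earlier |  |
| Monday's | 0.30 M | 0.68 M | 60 °C | run made earlier |  |
| north-east | 0.30 M | 0.900 M | 70 °C |  | 25 min |
| west | 0.30 M | 0.900 M | 45 °C |  | 25 min |
| north | 0.30 M | 0.900 M |  | at 20 °C until 20 min, from then on at 70 °C | 25 min |
| north-west | 0.30 M | 0.900 M | 20 °C |  | 25 min |

- Friday's (time / min: product / %, solid substrate / %): 30.0: 28.9, 46.9; 60.0: 74.3, 0.9; 90.0: 95.7, 0; 120: 99.1, 0.3; 150: 99.3, 0; 180: 100.3, 0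
- Monday's (time / min: product / %, solid substrate / %): 3.00: 3.7, 94.0; 10.0: 18.0, 79.8; 15.0: 28.5, 68.2; 25.0: 50.1, 47.1; 40.0: 80.6, 16.1; 50.0: 99.7, 0.5

(readings scatter by 0.5 percentage points)

- solid, in amounts per volume of the solution: solid substrate
- steps that have been proposed: solid substrate <-> starting material; reagent + intermediate -> product; starting material -> intermediate
- at the start none of the solid substrate is in solution
- what has only dissolved of solid substrate counts as not reacted

* the flask with the highest amount of product, in percent of the solid substrate charged ("all alike" if they lie within 1.5 percentage points) (north-east / west / north / north-west / all alike)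
* final product, as a percentage of the solid substrate charged, in north-east
* final product, as a percentage of the solid substrate charged, in west
* final product, as a percentage of the solid substrate charged, in north
* final product, as a percentage of the solid substrate charged, in north-west

Two times count. The feed time T is how long the charge needs to dissolve at the pace of the solid's fall: 56.5 min from Friday's solid at 32 °C, 47.5 min from Monday's at 60 °C. The life τ is how long dissolved material lasts before it becomes product. Friday's pool, with the solid down to 0.9%, falls from 24.8% to 4.30% in 30.0 min, so τ reads 17.1 min. Monday's pool reads near 3.05%, and a steady pool equals τ/T, so τ reads 1.45 min.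

Stepping both times by a constant factor per degree, I get τ 0.600 min and T 44.6 min at 70 °C. Their ratio is the hold-up h, the share of the charge sitting in solution under steady feed: 1.34%. Because τ is far shorter than T there, I take dissolving as the rate-limiting step and reckon product as t/T − h: 54.7% in north-east. West, with h 10.4%, I reckon at 37.5%.

At 20 °C, τ is 49.3 min and T is 60.9 min. The window is shorter than τ, so I let the pool fill, and I reckon north-west at 8.85%. North's hot stretch is far longer than τ, so I take its pool down to h and reckon north at 42.7%.

The forecast, from “Solid disappears linearly”, puts north-east first: 54%, west 38%, north 42%, north-west 7.5%, below mine in north-west.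

The flasks give north-east on top with 52.0%, then north 44.2%, west 42.4%, north-west 7.47%.

solid substrate ⇌ starting material, rate k1*(cs1 - [starting material]) while solid is left; crystals form when [starting material] > cs1 (solubility = 0.260 M, k = 4.10 × 10⁻⁴ s⁻¹); reagent + intermediate → product (k = 0.00510 M⁻¹ s⁻¹, Ea = 59.0 kJ mol⁻¹); starting material → intermediate (k = 3.40 × 10⁻⁴ s⁻¹, Ea = 85.0 kJ mol⁻¹); (constants at 20 °C) In north-east at 25.0 min, starting material 0.644% and intermediate 0.273% make a pool of 0.917%, against my hold-up of 1.34%. A run of north with 1.2 M of solid substrate shows what takes the forecast's percentages wrong: h and t/T are both shares of the charge, so at the same dissolving pace in M per minute my 42.7% shrinks to 10.7%, and that neighbour flask gives 11.0%.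

The runs are calculated for substances that don't exist.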